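**Target check.** The SMILES is 7-O-methylquercetin (rhamnetin) carrying sulfate esters at O3, O5 and O4′, with a free 3′-OH. It is a planar, achiral flavonol, so there are no stereocenters to set.

**Assumption:** the product is isolated as its sodium salt after ion exchange. The free-acid SMILES is drawn, as in the target.

**Retrosynthesis**
- The target comes from hydrogenolysis of a 3′-O-benzyl tri-sulfate. The sulfates go on last, on the free 3-, 5- and 4′-OH groups of a 3′-O-benzyl flavonol.
- The flavonol C-ring (O1–C2, 3-OH) is formed by Algar–Flynn–Oyamada (AFO) oxidative cyclization of a 2′-hydroxychalcone.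
- The chalcone comes from Claisen–Schmidt condensation of two commercial aromatics. The A-ring and B-ring are already fully substituted, so the only ring formed is the C-ring.
- The 3′-OH is masked as a benzyl ether because 4′-OH and 3′-OH cannot be differentiated on rhamnetin itself. The benzyl ether is removed after sulfation.

---

**Step 1**
Reactants: 1 (2′,6′-dihydroxy-4′-methoxyacetophenone) and 2 (3-benzyloxy-4-hydroxybenzaldehyde)
Product: 3 ((E)-3-[3-(benzyloxy)-4-hydroxyphenyl]-1-(2,6-dihydroxy-4-methoxyphenyl)prop-2-en-1-one)
Conditions: KOH (50% aq., large excess), EtOH, rt, 48 h; then 1 M HCl to pH ~3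
Reagents that add atoms: none (KOH is only a base; water is lost)
Why: Claisen–Schmidt (aldol/dehydration) condensation of the acetophenone enolate with the non-enolizable aldehyde gives the thermodynamic E-enone. Excess base is needed to deprotonate the three phenols, and the chelated 2′/6′-OH groups do not interfere.

**Step 2**
Reactants: 3
Product: 4 (3′-O-benzylrhamnetin: 3-(benzyloxy)… i.e. 2-[3-(benzyloxy)-4-hydroxyphenyl]-3,5-dihydroxy-7-methoxychromen-4-one)
Conditions: 30% H2O2 (excess), 2 M NaOH (aq.), MeOH, 0 °C to rt, 24 h; then HCl to pH 3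
Reagents that add atoms: hydrogen peroxide, OO
Why: Algar–Flynn–Oyamada reaction. Phenoxide-assisted epoxidation of the enone and 6-endo ring closure give the 3-hydroxyflavanone, which is oxidized in situ to the flavonol. The transient C2/C3 stereocenters are destroyed on aromatization, so the product is achiral. The benzyl ether survives the conditions.

**Step 3**
Reactants: 4
Product: 5 (3′-O-benzylrhamnetin 3,5,4′-tri-O-sulfate)
Conditions: SO3·NEt3 (15 equiv), dry MeCN, microwave 100 °C, 1–3 h; then aq. NaHCO3 and Na⁺ ion exchange (Dowex 50W-Na⁺)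
Reagents that add atoms: sulfur trioxide–triethylamine complex, CCN(CC)CC.O=S(=O)=O
Why: Amine·SO3 complexes sulfate phenolic OH groups. The only free OH groups in 4 are 3-OH, 4′-OH and the chelated 5-OH, so excess reagent at elevated temperature sulfates all three. The 3′-OBn is inert to these conditions, and no acid is used, so the aryl sulfates are not hydrolyzed.

**Step 4**
Reactants: 5
Product: 6 (rhamnetin 3,5,4′-tri-O-sulfate, target)
Conditions: H2 (1 atm), 10% Pd/C, MeOH/H2O 9:1, rt, 5 h; filter through Celite, then C18 or Sephadex purification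
Reagents that add atoms: none (H2 adds only hydrogen; toluene is lost)
Why: Catalytic hydrogenolysis cleaves the benzyl ether to free the 3′-OH. Aryl sulfate salts, the C2=C3 enone and the aryl OMe are stable to Pd/C at 1 atm in neutral medium.

---

**Compound list**

| No. | Name | SMILES | Role |
|---|---|---|---|
| 1 | 2′,6′-Dihydroxy-4′-methoxyacetophenone | CC(=O)c1c(O)cc(OC)cc1O | starting material |
| 2 | 3-(Benzyloxy)-4-hydroxybenzaldehyde | O=Cc1ccc(O)c(OCc2ccccc2)c1 | starting material |
| 3 | (E)-3-[3-(Benzyloxy)-4-hydroxyphenyl]-1-(2,6-dihydroxy-4-methoxyphenyl)prop-2-en-1-one | COc1cc(O)c(C(=O)/C=C/c2ccc(O)c(OCc3ccccc3)c2)c(O)c1 | intermediate |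
| 4 | 3′-O-Benzylrhamnetin | COc1cc(O)c2c(=O)c(O)c(-c3ccc(O)c(OCc4ccccc4)c3)oc2c1 | intermediate |
| 5 | 3′-O-Benzylrhamnetin 3,5,4′-tri-O-sulfate | COc1cc(OS(=O)(=O)O)c2c(=O)c(OS(=O)(=O)O)c(-c3ccc(OS(=O)(=O)O)c(OCc4ccccc4)c3)oc2c1 | intermediate |
| 6 | Rhamnetin 3,5,4′-tri-O-sulfate | COc1cc(OS(=O)(=O)O)c2c(=O)c(OS(=O)(=O)O)c(-c3ccc(OS(=O)(=O)O)c(O)c3)oc2c1 | target |

**Atom check:**
- 1 + 2 − H2O gives 3 (C23H20O6).
- 3 + 2 [O] (from H2O2, which is used in excess) − H2O gives 4 (C23H18O7).
- 4 + 3 SO3 gives 5 (C23H18O16S3).
- 5 − C7H6 (toluene, after H2 addition) gives 6 (C16H12O16S3), which matches rhamnetin plus three SO3.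

**Totals:** 4 steps; longest linear sequence 4 steps (from 1 and 2).

**Three steps most likely to fail**
1. **Step 2 (AFO with free 5-OH and 4′-OH).** Aurone formation or over-oxidation can give low yields. Fallback: protect the two phenols as MOM ethers (5-OMOM on 1, 4′-OMOM on 2), run the chalcone and AFO sequence, remove the MOM groups with HCl/MeOH, then sulfate. Alternatively, make the flavone by I2/DMSO cyclization and install the 3-OH by enolate hydroxylation.
2. **Step 3 (sulfation of the H-bonded 5-OH, and stability of the 5-sulfate).** The 5-OH may stay unsulfated, or the 5-sulfate may hydrolyze during workup. Fallback: use a protected-sulfate approach. Treat 4 with Cl3CCH2OSO2Cl and DMAP to give the tris(trichloroethyl sulfate), then remove the trichloroethyl groups with Zn/NH4OAc or Pd-free ammonium formate, and finally remove the Bn group.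
3. **Step 4 (Pd/C hydrogenolysis of the very polar tri-sulfate).** Catalyst poisoning or sluggish conversion is possible. Fallback: use a 3′-O-allyl ether in place of the benzyl ether (3-allyloxy-4-hydroxybenzaldehyde in Step 1) and remove it with Pd(PPh3)4/morpholine, which avoids H2 and is compatible with the sulfates.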